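**Plan**

1. Ring numbering used throughout: C1 (C=O), C2 (acyl), C3 (C–OH), C4 (prenyl), C5 (C–OH), C6 (gem-diprenyl). Oxygen on C1, C3 and C5 around a quaternary C6 that cannot aromatise is the pattern left when a siloxyalkyne inserts into a 4,4-disubstituted 3-siloxycyclobutenone.
2. Retrosynthesis: the side-chain ketone is taken back to a silyl-protected carbinol and the two enols to silyl enol ethers. The ring is then cut at C1–C2 and C3–C4 (C1–C6 opens and recloses within the same cascade) into a triprenyl siloxycyclobutenone (C1, C4, C5, C6) and a siloxyalkyne (C2, C3 and the side chain).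
3. The cyclobutenone is cut across its four-membered ring into diprenylketene and a prenyl-substituted siloxyalkyne. Both siloxyalkynes are traced to esters by one-carbon homologation to ynolates.
4. Forward order: prenyl siloxyalkyne; diprenylacetyl chloride from malonate; ketene–alkyne [2+2] to the four-membered ring; thermal cascade with the second siloxyalkyne to the six-membered ring; carbinol unmasking, oxidation, desilylation.
5. Stereochemistry: the target has no stereocentre. The single (R)-carbinol centre, bought in the hydroxy ester, is a carrier that passes through the cascade untouched and is erased by the oxidation.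

Key step: step 10

Remark: 4-methylpent-3-enoic acid 1 is taken to be a purchasable acid. It is the ester of this acid, not of 5-methylhex-4-enoic acid, that homologates to the prenyl-substituted siloxyalkyne, because the ynolate carries the ester's acyl substituent unchanged on its β-carbon.

**Route**

Step 1
Reactants: 1 4-methylpent-3-enoic acid
Product: 2 methyl 4-methylpent-3-enoate
Conditions: MeI, K2CO3, DMF, rt
Reagents that add atoms: iodomethane, CI
Why: SN2 O-methylation of the carboxylate under non-acidic conditions avoids the lactonisation and double-bond migration that Fischer esterification of a β,γ-unsaturated acid would invite.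

Step 2
Reactants: 2 methyl 4-methylpent-3-enoate
Product: 5 triisopropyl[(5-methylhex-4-en-1-yn-1-yl)oxy]silane, via dibromo enolate 3 (not isolated), via lithium ynolate 4 (not isolated)
Conditions: CH2Br2, lithium 2,2,6,6-tetramethylpiperidide, THF, −78 °C, then 2; LiN(SiMe3)2, −78 → −20 °C; n-BuLi, −78 °C → rt; i-Pr3SiCl, −78 °C → rt
Reagents that add atoms: dibromomethane, BrCBr; chlorotriisopropylsilane, CC(C)[Si](Cl)(C(C)C)C(C)C
Why: Kowalski ester homologation stopped at the ynolate: LiCHBr2 adds to the ester, the dibromo enolate undergoes bromine–lithium exchange and 1,2-shift of the prenyl CH2, and the bulky chlorosilane should silylate the ynolate on oxygen.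

Step 3
Reactants: 6 dimethyl malonate; 7 1-bromo-3-methylbut-2-ene (prenyl bromide)
Product: 8 dimethyl 2,2-bis(3-methylbut-2-en-1-yl)malonate
Conditions: NaH (2.3 equiv), 7 (2.3 equiv), THF, 0 °C → reflux
Reagents that add atoms: none
Why: Malonic ester synthesis, in which two successive SN2 alkylations of the malonate enolate at the primary allylic carbon of the bromide should install both prenyl groups in one operation.

Step 4
Reactants: 8 dimethyl 2,2-bis(3-methylbut-2-en-1-yl)malonate
Product: 9 2,2-bis(3-methylbut-2-en-1-yl)malonic acid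
Conditions: KOH, MeOH/H2O, reflux; then cold 2 M HCl
Reagents that add atoms: potassium hydroxide, [K+].[OH-]
Why: Saponification of both methyl esters with hot aqueous-alcoholic hydroxide overcomes the hindrance at the quaternary carbon, and the trisubstituted alkenes are inert to base and to brief cold acidification.

Step 5
Reactants: 9 2,2-bis(3-methylbut-2-en-1-yl)malonic acid
Product: 10 5-methyl-2-(3-methylbut-2-en-1-yl)hex-4-enoic acid
Conditions: pyridine, reflux
Reagents that add atoms: none
Why: Thermal decarboxylation of a geminal diacid through the cyclic six-membered transition state, run in pyridine so that no free strong acid can lactonise the acid onto a prenyl double bond.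

Step 6
Reactants: 10 5-methyl-2-(3-methylbut-2-en-1-yl)hex-4-enoic acid
Product: 11 5-methyl-2-(3-methylbut-2-en-1-yl)hex-4-enoyl chloride
Conditions: (COCl)2, DMF (cat.), CH2Cl2, 0 °C → rt; used crude
Reagents that add atoms: oxalyl chloride, ClC(=O)C(=O)Cl
Why: Vilsmeier-type activation by DMF-catalysed oxalyl chloride forms the acid chloride at low temperature with only gaseous by-products, which limits addition of HCl to the alkenes.

Step 7
Reactants: 11 5-methyl-2-(3-methylbut-2-en-1-yl)hex-4-enoyl chloride; 5 triisopropyl[(5-methylhex-4-en-1-yn-1-yl)oxy]silane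
Product: 13 2,4,4-tris(3-methylbut-2-en-1-yl)-3-(triisopropylsilyloxy)cyclobut-2-en-1-one, via diprenylketene 12 (not isolated)
Conditions: Et3N (1.5 equiv), CH2Cl2, 0 → 40 °C
Reagents that add atoms: none
Why: Dehydrochlorination gives the dialkylketene, which should undergo the known ketene–ynol ether [2+2] cycloaddition with the nucleophilic alkyne β-carbon bonding to the ketene carbonyl carbon, at a temperature below that at which the product cyclobutenone ring-opens.

Step 8
Reactants: 14 ethyl (R)-2-hydroxy-4-phenylbutanoate
Product: 15 ethyl (R)-4-phenyl-2-(triethylsilyloxy)butanoate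
Conditions: Et3SiCl, imidazole, DMF, 0 °C → rt
Reagents that add atoms: chlorotriethylsilane, CC[Si](Cl)(CC)CC
Why: Imidazole-promoted silylation of the secondary alcohol, which does not touch the stereocentre.

Step 9
Reactants: 15 ethyl (R)-4-phenyl-2-(triethylsilyloxy)butanoate
Product: 18 (R)-triethyl{[1-phenyl-5-(triisopropylsilyloxy)pent-4-yn-3-yl]oxy}silane, via dibromo enolate 16 (not isolated), via lithium ynolate 17 (not isolated)
Conditions: CH2Br2, lithium 2,2,6,6-tetramethylpiperidide, THF, −78 °C, then 15; LiN(SiMe3)2, −78 → −20 °C; n-BuLi, −78 °C → rt; i-Pr3SiCl, −78 °C → rt; base-washed silica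
Reagents that add atoms: dibromomethane, BrCBr; chlorotriisopropylsilane, CC(C)[Si](Cl)(C(C)C)C(C)C
Why: Kowalski homologation to the ynolate, in which the siloxy-bearing carbon should migrate with retention, as α-heteroatom-substituted carbons do in homologations of protected α-amino esters, followed by O-silylation with the bulky chlorosilane.

Step 10
Reactants: 13 2,4,4-tris(3-methylbut-2-en-1-yl)-3-(triisopropylsilyloxy)cyclobut-2-en-1-one; 18 (R)-triethyl{[1-phenyl-5-(triisopropylsilyloxy)pent-4-yn-3-yl]oxy}silane
Product: 22 (R)-4,6,6-tris(3-methylbut-2-en-1-yl)-2-[3-phenyl-1-(triethylsilyloxy)propyl]-3,5-bis(triisopropylsilyloxy)cyclohexa-2,4-dien-1-one, via vinylketene 19 (not isolated), via vinylcyclobutenone 20 (not isolated), via dienylketene 21 (not isolated)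
Conditions: 18 (2 equiv), toluene (0.5 M), 80 → 110 °C, sealed tube, Ar, base-washed glassware
Reagents that add atoms: none
Why: Thermal 4π ring opening of 13 (its C1–C4 bond) gives siloxyvinylketene 19, whose ketene C=C adds alkyne 18 in a [2+2] cycloaddition, the ketene carbonyl carbon bonding to the alkyne carbon remote from oxygen (product bond C1–C2) and the ketene α-carbon to the siloxy-bearing carbon (product bond C3–C4), to give 20. A second, reversible 4π opening of 20 gives dienylketene 21, and the isomer with the ketene and siloxyvinyl arms cis closes C1–C6 by thermal disrotatory 6π-electrocyclisation, which is the only ring closure kept in the product. The closest known reaction is the Danheiser benzannulation of cyclobutenones with siloxyalkynes, in the variant where a 4,4-disubstituted cyclobutenone ends at a cyclohexa-2,4-dienone. No new stereocentre results, since C6 carries two identical prenyl groups, the C4 centre of 20 is erased on ring opening, and the carbinol centre of 18 is a spectator. The step needs the regiochemistry of the ketene–alkyne addition, which the polarisation of the siloxyalkyne secures, and intermolecular trapping ahead of reclosure or ketene–prenyl cycloaddition, which the excess of 18 and the concentrated solution favour. Aromatisation cannot follow because C6 is quaternary, so the cascade should stop at the bis-silyl enol ether of the target ring.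

Step 11
Reactants: 22 (R)-4,6,6-tris(3-methylbut-2-en-1-yl)-2-[3-phenyl-1-(triethylsilyloxy)propyl]-3,5-bis(triisopropylsilyloxy)cyclohexa-2,4-dien-1-one
Product: 23 (R)-2-(1-hydroxy-3-phenylpropyl)-4,6,6-tris(3-methylbut-2-en-1-yl)-3,5-bis(triisopropylsilyloxy)cyclohexa-2,4-dien-1-one
Conditions: HF·pyridine, excess pyridine, THF, 0 °C
Reagents that add atoms: none
Why: Buffered fluoride desilylation should cleave the small triethylsilyl ether much faster than the two triisopropylsilyl enol ethers, which are shielded by their isopropyl groups and flanking ring substituents.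

Step 12
Reactants: 23 (R)-2-(1-hydroxy-3-phenylpropyl)-4,6,6-tris(3-methylbut-2-en-1-yl)-3,5-bis(triisopropylsilyloxy)cyclohexa-2,4-dien-1-one
Product: 24 4,6,6-tris(3-methylbut-2-en-1-yl)-2-(3-phenylpropanoyl)-3,5-bis(triisopropylsilyloxy)cyclohexa-2,4-dien-1-one
Conditions: Dess–Martin periodinane, pyridine, CH2Cl2, 0 °C → rt
Reagents that add atoms: none
Why: Dess–Martin oxidation of the secondary carbinol under buffered, non-aqueous conditions should spare the silyl enol ethers and prenyl groups and removes the only stereocentre of the route.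

Step 13
Reactants: 24 4,6,6-tris(3-methylbut-2-en-1-yl)-2-(3-phenylpropanoyl)-3,5-bis(triisopropylsilyloxy)cyclohexa-2,4-dien-1-one
Product: 25 helilupolone
Conditions: Bu4NF, AcOH, THF, 0 °C, Ar; aqueous work-up at pH 5
Reagents that add atoms: none
Why: Fluoride-mediated desilylation of the two vinylogous silyl esters, with acetic acid protonating the enolate as it forms, should release the air- and base-sensitive β-triketone directly as the dienol tautomer of the target.

**Compound list**

1 | 4-methylpent-3-enoic acid | CC(C)=CCC(=O)O | starting material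
2 | methyl 4-methylpent-3-enoate | COC(=O)CC=C(C)C | intermediate
3 | lithium 1,1-dibromo-5-methylhexa-1,4-dien-2-olate | [Li]OC(CC=C(C)C)=C(Br)Br | intermediate (not isolated)
4 | lithium 5-methylhex-4-en-1-yn-1-olate | [Li]OC#CCC=C(C)C | intermediate (not isolated)
5 | triisopropyl[(5-methylhex-4-en-1-yn-1-yl)oxy]silane | CC(C)[Si](C(C)C)(C(C)C)OC#CCC=C(C)C | intermediate
6 | dimethyl malonate | COC(=O)CC(=O)OC | starting material
7 | 1-bromo-3-methylbut-2-ene (prenyl bromide) | CC(C)=CCBr | starting material
8 | dimethyl 2,2-bis(3-methylbut-2-en-1-yl)malonate | COC(=O)C(CC=C(C)C)(CC=C(C)C)C(=O)OC | intermediate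
9 | 2,2-bis(3-methylbut-2-en-1-yl)malonic acid | OC(=O)C(CC=C(C)C)(CC=C(C)C)C(=O)O | intermediate
10 | 5-methyl-2-(3-methylbut-2-en-1-yl)hex-4-enoic acid | OC(=O)C(CC=C(C)C)CC=C(C)C | intermediate
11 | 5-methyl-2-(3-methylbut-2-en-1-yl)hex-4-enoyl chloride | ClC(=O)C(CC=C(C)C)CC=C(C)C | intermediate
12 | 5-methyl-2-(3-methylbut-2-en-1-yl)hexa-1,4-dien-1-one (diprenylketene) | O=C=C(CC=C(C)C)CC=C(C)C | intermediate (not isolated)
13 | 2,4,4-tris(3-methylbut-2-en-1-yl)-3-(triisopropylsilyloxy)cyclobut-2-en-1-one | O=C1C(CC=C(C)C)=C(O[Si](C(C)C)(C(C)C)C(C)C)C1(CC=C(C)C)CC=C(C)C | intermediate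
14 | ethyl (R)-2-hydroxy-4-phenylbutanoate | CCOC(=O)[C@@H](CCc1ccccc1)O | starting material
15 | ethyl (R)-4-phenyl-2-(triethylsilyloxy)butanoate | CCOC(=O)[C@@H](CCc1ccccc1)O[Si](CC)(CC)CC | intermediate
16 | lithium (R)-1,1-dibromo-5-phenyl-3-(triethylsilyloxy)pent-1-en-2-olate | [Li]OC(=C(Br)Br)[C@@H](CCc1ccccc1)O[Si](CC)(CC)CC | intermediate (not isolated)
17 | lithium (R)-5-phenyl-3-(triethylsilyloxy)pent-1-yn-1-olate | [Li]OC#C[C@@H](CCc1ccccc1)O[Si](CC)(CC)CC | intermediate (not isolated)
18 | (R)-triethyl{[1-phenyl-5-(triisopropylsilyloxy)pent-4-yn-3-yl]oxy}silane | CC(C)[Si](C(C)C)(C(C)C)OC#C[C@@H](CCc1ccccc1)O[Si](CC)(CC)CC | intermediate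
19 | 7-methyl-2,4-bis(3-methylbut-2-en-1-yl)-3-(triisopropylsilyloxy)octa-1,3,6-trien-1-one (vinylketene) | O=C=C(CC=C(C)C)C(O[Si](C(C)C)(C(C)C)C(C)C)=C(CC=C(C)C)CC=C(C)C | intermediate (not isolated)
20 | 4-(3-methylbut-2-en-1-yl)-4-[5-methyl-2-(3-methylbut-2-en-1-yl)-1-(triisopropylsilyloxy)hexa-1,4-dien-1-yl]-2-[(R)-3-phenyl-1-(triethylsilyloxy)propyl]-3-(triisopropylsilyloxy)cyclobut-2-en-1-one (both C4 epimers) | O=C1C([C@@H](CCc2ccccc2)O[Si](CC)(CC)CC)=C(O[Si](C(C)C)(C(C)C)C(C)C)C1(CC=C(C)C)C(O[Si](C(C)C)(C(C)C)C(C)C)=C(CC=C(C)C)CC=C(C)C | intermediate (not isolated)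
21 | (3E)-9-methyl-4,6-bis(3-methylbut-2-en-1-yl)-2-[(R)-3-phenyl-1-(triethylsilyloxy)propyl]-3,5-bis(triisopropylsilyloxy)deca-1,3,5,8-tetraen-1-one (dienylketene, ketene and siloxyvinyl arms cis) | O=C=C([C@@H](CCc1ccccc1)O[Si](CC)(CC)CC)/C(O[Si](C(C)C)(C(C)C)C(C)C)=C(CC=C(C)C)\C(O[Si](C(C)C)(C(C)C)C(C)C)=C(CC=C(C)C)CC=C(C)C | intermediate (not isolated)
22 | (R)-4,6,6-tris(3-methylbut-2-en-1-yl)-2-[3-phenyl-1-(triethylsilyloxy)propyl]-3,5-bis(triisopropylsilyloxy)cyclohexa-2,4-dien-1-one | O=C1C([C@@H](CCc2ccccc2)O[Si](CC)(CC)CC)=C(O[Si](C(C)C)(C(C)C)C(C)C)C(CC=C(C)C)=C(O[Si](C(C)C)(C(C)C)C(C)C)C1(CC=C(C)C)CC=C(C)C | intermediate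
23 | (R)-2-(1-hydroxy-3-phenylpropyl)-4,6,6-tris(3-methylbut-2-en-1-yl)-3,5-bis(triisopropylsilyloxy)cyclohexa-2,4-dien-1-one | O=C1C([C@@H](CCc2ccccc2)O)=C(O[Si](C(C)C)(C(C)C)C(C)C)C(CC=C(C)C)=C(O[Si](C(C)C)(C(C)C)C(C)C)C1(CC=C(C)C)CC=C(C)C | intermediate
24 | 4,6,6-tris(3-methylbut-2-en-1-yl)-2-(3-phenylpropanoyl)-3,5-bis(triisopropylsilyloxy)cyclohexa-2,4-dien-1-one | O=C1C(C(=O)CCc2ccccc2)=C(O[Si](C(C)C)(C(C)C)C(C)C)C(CC=C(C)C)=C(O[Si](C(C)C)(C(C)C)C(C)C)C1(CC=C(C)C)CC=C(C)C | intermediate
25 | helilupolone, 3,5-dihydroxy-4,6,6-tris(3-methylbut-2-en-1-yl)-2-(3-phenylpropanoyl)cyclohexa-2,4-dien-1-one | CC(C)=CCC1=C(O)C(CC=C(C)C)(CC=C(C)C)C(=O)C(C(=O)CCc2ccccc2)=C1O | target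

**Step count**

Total: 13 steps. Longest linear sequence: 9 steps (3, 4, 5, 6, 7, 10, 11, 12, 13).

**Steps most likely to fail**

Step 10. The vinylketene may reclose to the cyclobutenone faster than it is trapped by the α-branched alkyne. The siloxyalkyne may isomerise by a 1,3-silyl shift at the temperature needed. A 1,5-hydrogen shift from a prenyl CH2 in the dienylketene may compete with closure onto the fully substituted terminus. The fallback gives up the cascade for the classical late-stage prenylation of an acylphloroglucinol; it sets out from prenyl bromide 7 and comes back at 25. 1-(2,4,6-Trihydroxyphenyl)-3-phenylpropan-1-one F1 would be made by Friedel–Crafts acylation of phloroglucinol with 3-phenylpropanoyl chloride (AlCl3, nitrobenzene). F1 would then be C-prenylated three times with 7 and NaOMe in MeOH at 0 °C. The second alkylation at the same ring carbon dearomatises the ring, so the product should be 25, to be separated from less prenylated congeners.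

Step 11. Fluoride may also strip the triisopropylsilyl enol ethers, a silyl group may migrate from the C3 oxygen to the freed carbinol, or the allylic carbinol may ionise and eliminate. The fallback merges deprotection and oxidation so that the free carbinol is never isolated; it sets out from 22 and comes back at 24. Treatment of 22 with IBX in DMSO at rt is known to cleave triethylsilyl ethers in the presence of bulkier silyl groups and to carry the liberated alcohol on to the carbonyl compound in the same flask. No new compound is made on the way.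

Step 9. Enolisation of the hindered α-siloxy ester may outrun addition of LiCHBr2, or the carbenoid rearrangement may stall because the migrating carbon is branched and oxygen-substituted. The fallback builds the ynolate from a terminal alkyne; it sets out from 15 and comes back at 18. Reduction of 15 with i-Bu2AlH (CH2Cl2, −78 °C) should give (R)-4-phenyl-2-(triethylsilyloxy)butanal F2. Ohira–Bestmann homologation (dimethyl (1-diazo-2-oxopropyl)phosphonate, K2CO3, MeOH) should then give (R)-triethyl[(5-phenylpent-1-yn-3-yl)oxy]silane F3; partial epimerisation here would be without consequence. Lithiation of F3 with n-BuLi and oxidation of the acetylide with t-BuOOLi (from t-BuOOH and LiN(SiMe3)2, THF, −78 → 0 °C) should give ynolate 17, which i-Pr3SiOSO2CF3 silylates on oxygen to 18.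

**Further compounds**

F1 | step 10 | 1-(2,4,6-trihydroxyphenyl)-3-phenylpropan-1-one | O=C(CCc1ccccc1)c1c(O)cc(O)cc1O
F0 | step 11 | none | none
F2 | step 9 | (R)-4-phenyl-2-(triethylsilyloxy)butanal | O=C[C@@H](CCc1ccccc1)O[Si](CC)(CC)CC
F3 | step 9 | (R)-triethyl[(5-phenylpent-1-yn-3-yl)oxy]silane | C#C[C@@H](CCc1ccccc1)O[Si](CC)(CC)CC
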